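## Retrosynthetic overview

1. Target ⇒ feruloylacetone + an O-terpenyl vanillin aldehyde, joined last by a boron-templated intermolecular aldol condensation (Pabon) at the terminal methyl of the diketone; feruloylacetone ⇒ vanillin + acetylacetone in the same way.
2. Aldehyde ⇒ vanillin + an all-equatorial cyclohexenol by Mitsunobu etherification with inversion at C1; the cyclohexenol ⇒ a carvone-type 4-silyloxy enone by Luche reduction.
3. That enone ⇒ a 6-silyloxy-4-alkylcyclohex-2-enone by MeLi addition, Dauben–Babler oxidative transposition (C2 methyl, C2=C3), Luche reduction (C4–OH) and a protecting-group/oxidation-state exchange at C1.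
4. 4-Alkylcyclohexenone ⇒ (S)-citronellal + methyl vinyl ketone by a catalyst-controlled intermolecular Michael addition (sets C5) and intramolecular aldol condensation; α′-hydroxylation then brings in the C1 oxygen.
5. Ring order: the cyclohexene ring is the only ring built (steps 1–2); both benzene rings come ready-made from vanillin.

Assumption: locants C1–C6 in the "Why" lines are those of the target's cyclohexene ring (C1 OAr, C2 Me, C4 OH, C5 side chain); the C1 centre made in step 3 is carried as an epimer mixture until step 10 erases it, so it (and the transient carbinols of 4 and 9) is left unspecified in names and SMILES.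

## Route

Step 1
Reactants: 1 (S)-citronellal; 2 methyl vinyl ketone
Product: 3 (2R,3S)-3,7-dimethyl-2-(3-oxobutyl)oct-6-enal
Conditions: (R)-2-[diphenyl(trimethylsilyloxy)methyl]pyrrolidine (10 mol %), ethyl 3,4-dihydroxybenzoate (20 mol %), 2 (1.5 equiv), neat, 4 °C, 36 h
Reagents that add atoms: none
Why: Intermolecular organocatalytic Michael addition (enamine activation): the bulky diphenyl(silyloxy)methyl group of the (R)-catalyst blocks one face of the aldehyde α-carbon, so 2 adds from the open face and sets the new centre as R under catalyst control, while the 3S centre of 1 is untouched.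

Step 2
Reactants: 3 (2R,3S)-3,7-dimethyl-2-(3-oxobutyl)oct-6-enal
Product: 5 (4R)-4-[(2S)-6-methylhept-5-en-2-yl]cyclohex-2-en-1-one, via aldol adduct 4 (not isolated)
Conditions: LiOH (20 mol %), i-PrOH, rt
Reagents that add atoms: none
Why: Intramolecular aldol condensation (second half of a Robinson-type annulation): the methyl ketone enolate closes the six-membered ring onto the aldehyde and E1cB loss of water gives the enone under conditions mild enough to keep the ring stereocentre.

Step 3
Reactants: 5 (4R)-4-[(2S)-6-methylhept-5-en-2-yl]cyclohex-2-en-1-one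
Product: 7 (4R)-6-hydroxy-4-[(2S)-6-methylhept-5-en-2-yl]cyclohex-2-en-1-one (epimer mixture at the carbinol carbon), via potassium dienolate 6 (not isolated)
Conditions: KN(SiMe3)2, THF, −78 °C; (±)-2-(phenylsulfonyl)-3-phenyloxaziridine, −78 °C; then AcOH
Reagents that add atoms: 2-(phenylsulfonyl)-3-phenyloxaziridine, O=S(=O)(N1OC1c1ccccc1)c1ccccc1
Why: Davis α′-hydroxylation: kinetic deprotonation gives the cross-conjugated dienolate, which takes oxygen from the oxaziridine without touching the side-chain alkene; the new carbinol (future C1) forms as an epimer mixture that does not matter because step 10 oxidises it away.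

Step 4
Reactants: 7 (4R)-6-hydroxy-4-[(2S)-6-methylhept-5-en-2-yl]cyclohex-2-en-1-one
Product: 8 (4R)-4-[(2S)-6-methylhept-5-en-2-yl]-6-[(triethylsilyl)oxy]cyclohex-2-en-1-one (epimer mixture at the silyloxy carbon)
Conditions: Et3SiCl, imidazole, CH2Cl2, 0 °C
Reagents that add atoms: triethylsilyl chloride, CC[Si](Cl)(CC)CC
Why: Silyl ether protection of the secondary alcohol stabilises the α-hydroxy ketone and gives a group that survives steps 5–8 yet can later be removed beside a TBS ether.

Step 5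
Reactants: 8 (4R)-4-[(2S)-6-methylhept-5-en-2-yl]-6-[(triethylsilyl)oxy]cyclohex-2-en-1-one
Product: 9 (4R)-1-methyl-4-[(2S)-6-methylhept-5-en-2-yl]-6-[(triethylsilyl)oxy]cyclohex-2-en-1-ol (epimer mixture at both oxygen-bearing carbons)
Conditions: MeLi, Et2O, −78 °C; then H2O
Reagents that add atoms: methyllithium, [Li]C
Why: 1,2-Addition of methyllithium to the enone carbonyl gives the tertiary allylic alcohol needed for transposition; the configuration of the new carbinol is irrelevant because that carbon becomes sp2 in step 6.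

Step 6
Reactants: 9 (4R)-1-methyl-4-[(2S)-6-methylhept-5-en-2-yl]-6-[(triethylsilyl)oxy]cyclohex-2-en-1-ol
Product: 10 (6R)-3-methyl-6-[(2S)-6-methylhept-5-en-2-yl]-4-[(triethylsilyl)oxy]cyclohex-2-en-1-one (epimer mixture at the silyloxy carbon)
Conditions: pyridinium chlorochromate ([C5H5NH][CrO3Cl], 2.5 equiv), 4 Å molecular sieves, CH2Cl2, rt
Reagents that add atoms: pyridinium chlorochromate, [O-][Cr](=O)(=O)Cl.c1cc[nH+]cc1
Why: Dauben–Babler oxidative 1,3-transposition of a tertiary allylic alcohol: chromium delivers oxygen to the far allylic terminus and oxidises it to the ketone, which places the double bond at C2=C3 next to the methyl group and the carbonyl at C4 without touching C5.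

Step 7
Reactants: 10 (6R)-3-methyl-6-[(2S)-6-methylhept-5-en-2-yl]-4-[(triethylsilyl)oxy]cyclohex-2-en-1-one
Product: 11 (1R,6R)-3-methyl-6-[(2S)-6-methylhept-5-en-2-yl]-4-[(triethylsilyl)oxy]cyclohex-2-en-1-ol (epimer mixture at the silyloxy carbon)
Conditions: NaBH4, CeCl3·7H2O, MeOH, −78 °C
Reagents that add atoms: none
Why: Luche 1,2-reduction: axial hydride attack on the half-chair enone, whose side chain sits equatorial, gives the equatorial C4 alcohol trans to the C5 side chain (4R of the target); any minor cis epimer is removed at enone 14.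

Step 8
Reactants: 11 (1R,6R)-3-methyl-6-[(2S)-6-methylhept-5-en-2-yl]-4-[(triethylsilyl)oxy]cyclohex-2-en-1-ol
Product: 12 (3R,4R)-3-[(tert-butyldimethylsilyl)oxy]-1-methyl-4-[(2S)-6-methylhept-5-en-2-yl]-6-[(triethylsilyl)oxy]cyclohex-1-ene (epimer mixture at the triethylsilyloxy carbon)
Conditions: t-BuMe2SiOTf, 2,6-lutidine, CH2Cl2, −78 → 0 °C
Reagents that add atoms: tert-butyldimethylsilyl trifluoromethanesulfonate, CC(C)(C)[Si](C)(C)OS(=O)(=O)C(F)(F)F
Why: Silyl triflate silylation protects the hindered C4 allylic alcohol as a TBS ether that is orthogonal to the TES ether on C1.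

Step 9
Reactants: 12 (3R,4R)-3-[(tert-butyldimethylsilyl)oxy]-1-methyl-4-[(2S)-6-methylhept-5-en-2-yl]-6-[(triethylsilyl)oxy]cyclohex-1-ene
Product: 13 (4R,5R)-4-[(tert-butyldimethylsilyl)oxy]-2-methyl-5-[(2S)-6-methylhept-5-en-2-yl]cyclohex-2-en-1-ol (epimer mixture at the carbinol carbon)
Conditions: pyridinium p-toluenesulfonate (10 mol %), MeOH/CH2Cl2, 0 °C
Reagents that add atoms: none
Why: Selective acid-catalysed methanolysis of a silyl ether: a secondary TES ether is cleaved far faster than a secondary TBS ether, so only the C1 hydroxyl is freed.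

Step 10
Reactants: 13 (4R,5R)-4-[(tert-butyldimethylsilyl)oxy]-2-methyl-5-[(2S)-6-methylhept-5-en-2-yl]cyclohex-2-en-1-ol
Product: 14 (4R,5R)-4-[(tert-butyldimethylsilyl)oxy]-2-methyl-5-[(2S)-6-methylhept-5-en-2-yl]cyclohex-2-en-1-one
Conditions: Dess–Martin periodinane, CH2Cl2, 0 °C → rt
Reagents that add atoms: none
Why: Dess–Martin oxidation of the allylic alcohol gives the carvone-type enone and merges both C1 epimers into one compound, at which point any C4 epimer from step 7 is separated.

Step 11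
Reactants: 14 (4R,5R)-4-[(tert-butyldimethylsilyl)oxy]-2-methyl-5-[(2S)-6-methylhept-5-en-2-yl]cyclohex-2-en-1-one
Product: 15 (1R,4R,5R)-4-[(tert-butyldimethylsilyl)oxy]-2-methyl-5-[(2S)-6-methylhept-5-en-2-yl]cyclohex-2-en-1-ol
Conditions: NaBH4, CeCl3·7H2O, MeOH, −78 °C
Reagents that add atoms: none
Why: Luche reduction as in carvone to cis-carveol: axial hydride attack gives the all-equatorial alcohol, with C1–OH cis to the C5 side chain and trans to the C4 silyl ether (1R).

Step 12
Reactants: 15 (1R,4R,5R)-4-[(tert-butyldimethylsilyl)oxy]-2-methyl-5-[(2S)-6-methylhept-5-en-2-yl]cyclohex-2-en-1-ol; 16 vanillin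
Product: 17 4-{[(1S,4R,5R)-4-[(tert-butyldimethylsilyl)oxy]-2-methyl-5-[(2S)-6-methylhept-5-en-2-yl]cyclohex-2-en-1-yl]oxy}-3-methoxybenzaldehyde
Conditions: PPh3, DIAD, THF, 0 °C → rt
Reagents that add atoms: none
Why: Mitsunobu etherification: the acidic phenol of vanillin (pKa about 7.4) displaces the activated equatorial allylic hydroxyl by SN2 with inversion, which places the aryl ether on C1 trans to the side chain and cis to the C4 oxygen (1S).

Step 13
Reactants: 17 4-{[(1S,4R,5R)-4-[(tert-butyldimethylsilyl)oxy]-2-methyl-5-[(2S)-6-methylhept-5-en-2-yl]cyclohex-2-en-1-yl]oxy}-3-methoxybenzaldehyde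
Product: 18 4-{[(1S,4R,5R)-4-hydroxy-2-methyl-5-[(2S)-6-methylhept-5-en-2-yl]cyclohex-2-en-1-yl]oxy}-3-methoxybenzaldehyde
Conditions: Bu4NF, THF, 0 °C → rt
Reagents that add atoms: none
Why: Fluoride-mediated desilylation frees the C4 hydroxyl; the aldehyde, the allyl aryl ether and both alkenes are inert to Bu4NF and no stereocentre is touched.

Step 14
Reactants: 16 vanillin; 19 acetylacetone
Product: 22 (E)-6-(4-hydroxy-3-methoxyphenyl)hex-5-ene-2,4-dione (feruloylacetone), via dibutoxyboron chelate of acetylacetone 20 (not isolated), via dibutoxyboron chelate of feruloylacetone 21 (not isolated)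
Conditions: 19 (3 equiv), B2O3, B(OBu)3, EtOAc, 70 °C; 16; n-BuNH2 (10 mol %), 70 °C; then 0.4 M aq. HCl, 50 °C
Reagents that add atoms: none
Why: Pabon aldol condensation: boron chelation blocks the central carbon of the diketone and directs the amine-catalysed condensation to a terminal methyl, the excess of 19 favours mono-condensation, and E1cB dehydration gives the E alkene.

Step 15
Reactants: 22 (E)-6-(4-hydroxy-3-methoxyphenyl)hex-5-ene-2,4-dione; 18 4-{[(1S,4R,5R)-4-hydroxy-2-methyl-5-[(2S)-6-methylhept-5-en-2-yl]cyclohex-2-en-1-yl]oxy}-3-methoxybenzaldehyde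
Product: 25 terpecurcumin B, via diisopropoxyboron chelate of feruloylacetone 23 (not isolated), via diisopropoxyboron chelate of the product 24 (not isolated)
Conditions: 22, B2O3, B(Oi-Pr)3, EtOAc, 60 °C; then 18; n-BuNH2 (20 mol %), 60 °C; then 5% aq. AcOH, rt
Reagents that add atoms: none
Why: Intermolecular aldol condensation (Pabon) joining the two fragments: 22 is chelated by boron in the presence of triisopropyl borate, a hindered secondary borate that scavenges water and exchanges only sluggishly with the free allylic hydroxyl of 18, the chelate reacts only at its remaining terminal methyl with aldehyde 18, dehydration gives the second E alkene, and mild hydrolysis releases the enolised diketone without touching the four stereocentres.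

## Compound list

1 | (S)-citronellal, (3S)-3,7-dimethyloct-6-enal | O=CC[C@@H](C)CCC=C(C)C | starting material
2 | methyl vinyl ketone (but-3-en-2-one) | CC(=O)C=C | starting material
3 | (2R,3S)-3,7-dimethyl-2-(3-oxobutyl)oct-6-enal | CC(=O)CC[C@H]([C@@H](C)CCC=C(C)C)C=O | intermediate
4 | (4R)-3-hydroxy-4-[(2S)-6-methylhept-5-en-2-yl]cyclohexan-1-one (aldol adduct, carbinol epimers) | O=C1CC(O)[C@@H]([C@@H](C)CCC=C(C)C)CC1 | intermediate (not isolated)
5 | (4R)-4-[(2S)-6-methylhept-5-en-2-yl]cyclohex-2-en-1-one | O=C1C=C[C@@H]([C@@H](C)CCC=C(C)C)CC1 | intermediate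
6 | potassium (4R)-4-[(2S)-6-methylhept-5-en-2-yl]cyclohexa-1,5-dien-1-olate | [K+].[O-]C1=CC[C@H]([C@@H](C)CCC=C(C)C)C=C1 | intermediate (not isolated)
7 | (4R)-6-hydroxy-4-[(2S)-6-methylhept-5-en-2-yl]cyclohex-2-en-1-one (epimers at the carbinol carbon) | O=C1C=C[C@@H]([C@@H](C)CCC=C(C)C)CC1O | intermediate
8 | (4R)-4-[(2S)-6-methylhept-5-en-2-yl]-6-[(triethylsilyl)oxy]cyclohex-2-en-1-one (epimers at the silyloxy carbon) | O=C1C=C[C@@H]([C@@H](C)CCC=C(C)C)CC1O[Si](CC)(CC)CC | intermediate
9 | (4R)-1-methyl-4-[(2S)-6-methylhept-5-en-2-yl]-6-[(triethylsilyl)oxy]cyclohex-2-en-1-ol (epimers at both oxygen-bearing carbons) | CC1(O)C=C[C@@H]([C@@H](C)CCC=C(C)C)CC1O[Si](CC)(CC)CC | intermediate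
10 | (6R)-3-methyl-6-[(2S)-6-methylhept-5-en-2-yl]-4-[(triethylsilyl)oxy]cyclohex-2-en-1-one (epimers at the silyloxy carbon) | CC[Si](CC)(CC)OC1C[C@H]([C@@H](C)CCC=C(C)C)C(=O)C=C1C | intermediate
11 | (1R,6R)-3-methyl-6-[(2S)-6-methylhept-5-en-2-yl]-4-[(triethylsilyl)oxy]cyclohex-2-en-1-ol (epimers at the silyloxy carbon) | CC[Si](CC)(CC)OC1C[C@H]([C@@H](C)CCC=C(C)C)[C@@H](O)C=C1C | intermediate
12 | (3R,4R)-3-[(tert-butyldimethylsilyl)oxy]-1-methyl-4-[(2S)-6-methylhept-5-en-2-yl]-6-[(triethylsilyl)oxy]cyclohex-1-ene (epimers at the triethylsilyloxy carbon) | CC[Si](CC)(CC)OC1C[C@H]([C@@H](C)CCC=C(C)C)[C@@H](O[Si](C)(C)C(C)(C)C)C=C1C | intermediate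
13 | (4R,5R)-4-[(tert-butyldimethylsilyl)oxy]-2-methyl-5-[(2S)-6-methylhept-5-en-2-yl]cyclohex-2-en-1-ol (epimers at the carbinol carbon) | OC1C[C@H]([C@@H](C)CCC=C(C)C)[C@@H](O[Si](C)(C)C(C)(C)C)C=C1C | intermediate
14 | (4R,5R)-4-[(tert-butyldimethylsilyl)oxy]-2-methyl-5-[(2S)-6-methylhept-5-en-2-yl]cyclohex-2-en-1-one | O=C1C[C@H]([C@@H](C)CCC=C(C)C)[C@@H](O[Si](C)(C)C(C)(C)C)C=C1C | intermediate
15 | (1R,4R,5R)-4-[(tert-butyldimethylsilyl)oxy]-2-methyl-5-[(2S)-6-methylhept-5-en-2-yl]cyclohex-2-en-1-ol | O[C@@H]1C[C@H]([C@@H](C)CCC=C(C)C)[C@@H](O[Si](C)(C)C(C)(C)C)C=C1C | intermediate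
16 | vanillin (4-hydroxy-3-methoxybenzaldehyde) | COc1cc(C=O)ccc1O | starting material
17 | 4-{[(1S,4R,5R)-4-[(tert-butyldimethylsilyl)oxy]-2-methyl-5-[(2S)-6-methylhept-5-en-2-yl]cyclohex-2-en-1-yl]oxy}-3-methoxybenzaldehyde | COc1cc(C=O)ccc1O[C@H]1C[C@H]([C@@H](C)CCC=C(C)C)[C@@H](O[Si](C)(C)C(C)(C)C)C=C1C | intermediate
18 | 4-{[(1S,4R,5R)-4-hydroxy-2-methyl-5-[(2S)-6-methylhept-5-en-2-yl]cyclohex-2-en-1-yl]oxy}-3-methoxybenzaldehyde | COc1cc(C=O)ccc1O[C@H]1C[C@H]([C@@H](C)CCC=C(C)C)[C@@H](O)C=C1C | intermediate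
19 | acetylacetone (pentane-2,4-dione) | CC(=O)CC(C)=O | starting material
20 | dibutoxyboron chelate of acetylacetone, drawn as the 2,2-dibutoxy-4,6-dimethyl-1,3,2-dioxaborinine | CC1=CC(C)=[O+][B-](OCCCC)(OCCCC)O1 | intermediate (not isolated)
21 | dibutoxyboron chelate of feruloylacetone, drawn as the 2,2-dibutoxy-1,3,2-dioxaborinine carrying methyl and (E)-4-hydroxy-3-methoxystyryl groups | COc1cc(/C=C/C2=CC(C)=[O+][B-](OCCCC)(OCCCC)O2)ccc1O | intermediate (not isolated)
22 | feruloylacetone, (E)-6-(4-hydroxy-3-methoxyphenyl)hex-5-ene-2,4-dione | COc1cc(/C=C/C(=O)CC(C)=O)ccc1O | intermediate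
23 | diisopropoxyboron chelate of feruloylacetone, drawn as the 2,2-di(propan-2-yloxy)-1,3,2-dioxaborinine carrying methyl and (E)-4-hydroxy-3-methoxystyryl groups | COc1cc(/C=C/C2=CC(C)=[O+][B-](OC(C)C)(OC(C)C)O2)ccc1O | intermediate (not isolated)
24 | diisopropoxyboron chelate of the product, drawn as the 2,2-di(propan-2-yloxy)-1,3,2-dioxaborinine of terpecurcumin B | COc1cc(/C=C/C2=CC(/C=C/c3ccc(O[C@H]4C[C@H]([C@@H](C)CCC=C(C)C)[C@@H](O)C=C4C)c(OC)c3)=[O+][B-](OC(C)C)(OC(C)C)O2)ccc1O | intermediate (not isolated)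
25 | terpecurcumin B, (1E,4Z,6E)-5-hydroxy-1-(4-hydroxy-3-methoxyphenyl)-7-(4-{[(1S,4R,5R)-4-hydroxy-2-methyl-5-[(2S)-6-methylhept-5-en-2-yl]cyclohex-2-en-1-yl]oxy}-3-methoxyphenyl)hepta-1,4,6-trien-3-one | COc1cc(/C=C/C(=O)/C=C(O)/C=C/c2ccc(O[C@H]3C[C@H]([C@@H](C)CCC=C(C)C)[C@@H](O)C=C3C)c(OC)c2)ccc1O | target

## Step count and risks

Total step count: 15. Longest linear sequence: 14 steps (steps 1–13, then step 15); step 14 is a one-step side branch.

Most likely to fail, first: step 7. The hydride must choose between the two faces of a ketone flanked by the branched side chain, and the trans:cis ratio at C4 may be only moderate. The fallback sets the C4 oxygen from an epoxide instead of by reduction; it sets out from enone 8 and comes back to the route at alcohol 11. Weitz–Scheffer epoxidation of 8 (t-BuOOH, DBU, CH2Cl2, 0 °C) puts the oxirane anti to the side chain and gives the epoxy ketone F1. Wittig methylenation (Ph3PCH3Br, KOt-Bu, THF, 0 °C) gives the exocyclic vinyl epoxide F2. SmI2 (2.2 equiv, THF/MeOH, −78 °C, Molander 1,4-reduction) then cleaves the allylic C–O bond and protonates the exocyclic carbon, which gives 11 with the C4–O bond next to the side chain untouched.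

Second: step 12. A Mitsunobu etherification at a hindered secondary allylic carbinol can leak to SN2′ ethers or dienes, or stall. The fallback makes the aryl–oxygen bond by SNAr instead of the alkyl–oxygen bond; it sets out from alcohol 15 and comes back at aldehyde 17. C1 is first inverted by Mitsunobu esterification with 4-nitrobenzoic acid (PPh3, DIAD, THF), which is more dependable for carveol-type alcohols, to give the 4-nitrobenzoate F3. Methanolysis (K2CO3, MeOH, rt) gives the epimeric alcohol F4. Its potassium alkoxide (KN(SiMe3)2, THF/DMF, 0 °C → rt) displaces fluoride from 4-fluoro-3-methoxybenzaldehyde with retention at C1 and gives 17.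

Third: step 15. The free allylic alcohol and the 1,4-dioxygenated cyclohexene (which can eliminate towards an arene) must survive borate exchange and chelate hydrolysis, and the amine can scramble unsymmetrical curcuminoids by retro-aldol. The fallback builds the diketone by a Claisen-type C-acylation instead; it sets out from silyl ether 17 and comes back at target 25. Wittig olefination of 17 with Ph3P=CHC(O)CH3 (toluene, 90 °C) gives the enone F5. Commercial ferulic acid is silylated on both oxygens (t-BuMe2SiCl, imidazole, DMF) to the bis-silyl ferulate F6, whose silyl ester is converted directly (oxalyl chloride, DMF cat., CH2Cl2) into the acid chloride F7. The lithium enolate of F5 (LiN(SiMe3)2, 2.2 equiv, THF, −78 °C; the second equivalent deprotonates the product) is acylated by F7 to the bis-silyl curcuminoid F8. HF·pyridine (THF, 0 °C → rt) removes both silyl groups and gives 25.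

Further compounds
F1 | step 7 | 5-[(2S)-6-methylhept-5-en-2-yl]-3-[(triethylsilyl)oxy]-7-oxabicyclo[4.1.0]heptan-2-one, oxirane anti to the side chain, (5R) at the side-chain carbon, silyloxy carbon as epimer mixture | CC[Si](CC)(CC)OC1C[C@H]([C@@H](C)CCC=C(C)C)[C@H]2O[C@H]2C1=O
F2 | step 7 | 2-methylidene-5-[(2S)-6-methylhept-5-en-2-yl]-3-[(triethylsilyl)oxy]-7-oxabicyclo[4.1.0]heptane, oxirane anti to the side chain, silyloxy carbon as epimer mixture | CC[Si](CC)(CC)OC1C[C@H]([C@@H](C)CCC=C(C)C)[C@H]2O[C@H]2C1=C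
F3 | step 12 | (1S,4R,5R)-4-[(tert-butyldimethylsilyl)oxy]-2-methyl-5-[(2S)-6-methylhept-5-en-2-yl]cyclohex-2-en-1-yl 4-nitrobenzoate | O=C(O[C@H]1C[C@H]([C@@H](C)CCC=C(C)C)[C@@H](O[Si](C)(C)C(C)(C)C)C=C1C)c1ccc(cc1)[N+](=O)[O-]
F4 | step 12 | (1S,4R,5R)-4-[(tert-butyldimethylsilyl)oxy]-2-methyl-5-[(2S)-6-methylhept-5-en-2-yl]cyclohex-2-en-1-ol | O[C@H]1C[C@H]([C@@H](C)CCC=C(C)C)[C@@H](O[Si](C)(C)C(C)(C)C)C=C1C
F5 | step 15 | (E)-4-(4-{[(1S,4R,5R)-4-[(tert-butyldimethylsilyl)oxy]-2-methyl-5-[(2S)-6-methylhept-5-en-2-yl]cyclohex-2-en-1-yl]oxy}-3-methoxyphenyl)but-3-en-2-one | CC(=O)/C=C/c1ccc(O[C@H]2C[C@H]([C@@H](C)CCC=C(C)C)[C@@H](O[Si](C)(C)C(C)(C)C)C=C2C)c(OC)c1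
F6 | step 15 | tert-butyldimethylsilyl (E)-3-{4-[(tert-butyldimethylsilyl)oxy]-3-methoxyphenyl}prop-2-enoate | COc1cc(/C=C/C(=O)O[Si](C)(C)C(C)(C)C)ccc1O[Si](C)(C)C(C)(C)C
F7 | step 15 | (E)-3-{4-[(tert-butyldimethylsilyl)oxy]-3-methoxyphenyl}prop-2-enoyl chloride | COc1cc(/C=C/C(Cl)=O)ccc1O[Si](C)(C)C(C)(C)C
F8 | step 15 | (1E,6E)-1-{4-[(tert-butyldimethylsilyl)oxy]-3-methoxyphenyl}-7-(4-{[(1S,4R,5R)-4-[(tert-butyldimethylsilyl)oxy]-2-methyl-5-[(2S)-6-methylhept-5-en-2-yl]cyclohex-2-en-1-yl]oxy}-3-methoxyphenyl)hepta-1,6-diene-3,5-dione | COc1cc(/C=C/C(=O)CC(=O)/C=C/c2ccc(O[C@H]3C[C@H]([C@@H](C)CCC=C(C)C)[C@@H](O[Si](C)(C)C(C)(C)C)C=C3C)c(OC)c2)ccc1O[Si](C)(C)C(C)(C)C
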